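Colleague, you asked for a quick number on this flask, and your hunch stands below as the forecast; here is my own reckoning first.

| flask | substrate | reagent in the second phase | remark | time | volume of the second phase over the first |
|---|---|---|---|---|---|
| elm | 1.1 M | 1.2 equiv | run made earlier |  |  |
| oak | 1.8 M | 1.2 equiv | run made earlier |  |  |
| cedar | 0.80 M | 0.60 equiv | run made earlier |  |  |
| flask | 0.80 M | 1.20 equiv |  | 25 h | 1.0 |

| run | time / h | target / % | substrate / % |
|---|---|---|---|
| elm | 2.50 | 5.8 | 94.5 |
| elm | 5.00 | 11.0 | 88.3 |
| elm | 8.00 | 16.5 | 82.4 |
| elm | 15.0 | 25.4 | 70.3 |
| elm | 30.0 | 37.2 | 52.8 |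
| oak | 2.50 | 6.1 | 92.7 |
| oak | 8.00 | 19.4 | 80.2 |
| oak | 15.0 | 28.1 | 67.0 |
| oak | 20.0 | 32.6 | 60.3 |
| oak | 30.0 | 38.6 | 49.4 |
| cedar | 2.50 | 2.5 | 96.4 |
| cedar | 8.00 | 8.4 | 92.6 |
| cedar | 15.0 | 13.7 | 84.8 |
| cedar | 20.0 | 17.3 | 81.4 |
| cedar | 30.0 | 22.6 | 74.3 |

(scatter of a reading: 0.5 percentage points)

- in the second phase: reagent in the second phase; everything else is in the first
- charges count per volume of the first phase; a concentration in a rate is the amount of a species over the volume of its own phase; every rate counts per litre of the first phase
- what may be going on: reagent in the reaction phase + target -> over-reacted product; reagent in the reaction phase <-> dormant form; substrate + reagent in the reaction phase -> target; reagent in the reaction phase <-> reagent in the second phase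
- the earlier runs hold the two phases in the same ratio of volumes as the flask asked about

* how much target there is at 25 h, in percent of the substrate charged
* part of the substrate charged that has reacted at 25 h

Each substrate that reacts takes one reagent, and each target that over-reacts takes one more, so a run's balance shows what has left the second phase, if little waits in the reaction phase or as dormant form. At one end, cedar has used 48.0% of its own charge by 30.0 h. I take the logarithm of charge over what remains, divided by time, as a drain constant w, a pseudo-first-order constant for the second phase: 0.0218 h⁻¹. Elm, with twice the equivalents, reads 0.0216 h⁻¹, so I keep cedar's, which has the flask's substrate concentration.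

At the other end, I take over-reacted product as g times the square of the reacted part x, and elm's last reading gives g = 0.449. Joining them, I set x + gx² equal to the equivalents times the drained part, 50.4% of the substrate charged. That gives x = 42.4% and target 34.3%.

The forecast says 30.5% target and 37% reacted, reasoning that “the rate saturates with reagent charge”; my target is higher than its figure.

The flask gives 32.6% target and 40.0% reacted, and the forecast held.

    reagent in the reaction phase + target → over-reacted product (k = 0.00130 M⁻¹ s⁻¹)
    reagent in the reaction phase ⇌ dormant form (K = 1.70, k = 3.00 × 10⁻⁴ s⁻¹)
    substrate + reagent in the reaction phase → target (k = 0.00170 M⁻¹ s⁻¹)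
    reagent in the reaction phase ⇌ reagent in the second phase, rate k4*([reagent in the reaction phase] - [reagent in the second phase]/K4) per volume of the first phase (partition coefficient = 75.0, kL = 6.50 × 10⁻⁴ s⁻¹)

In the flask at 25.0 h, reagent in the reaction phase has a half-life of 0.24 h by the step to target, far shorter than the 25 h run, and it is made at 0.996 times the rate at which it is used up, each step taken net, while reagent in the second phase stands at 59.7% of its charge against the 58.0% that w leaves. Read at 4.0 d, the same flask holds 16.1% of that charge in the second phase, where w leaves 12.3%.

Readings and results are calculated with made-up constants; the scatter is artificial.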